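**Plan**
- Retrosynthesis (flavanone numbering O1, C2, C3, C4, C4a, C5–C8, C8a): first the four MOM acetal C–O bonds are cut; then ring C at C2–C3 and O1–C8a, giving the ring B aldehyde and a ring A methyl ketone with F on C8a; then the acetyl (C4–C4a) and geranyl (C6–C1'') bonds, back to 5-fluororesorcinol.
- Enabling feature: C8a is ortho to the C4 carbonyl and meta to both ring A oxygens (O5, O7), so C8a(F)=C4a–C4=O is a vinylogous acyl fluoride. With C3 as enol silane, the ketone is a four-atom C3–C4–C4a–C8a donor–acceptor unit that takes up the aldehyde C=O in a formal [4+2] annulation.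
- Forward: ring A is substituted by two directed metalations (geranyl between the two OMOM groups, then acetyl between F and OMOM). Ring B comes from 5-hydroxyvanillin. Ring C is the only ring formed and closes in step 6; deprotection ends the route.
- Stereochemistry: C2 (S) is set by catalyst-controlled Si-face addition to the aldehyde in step 6, and its C–O bond is never broken afterwards. The (E)-alkene comes with geranyl bromide. The fluorine position also fixes 6- versus 8-geranyl regiochemistry.

Key step: step 6

Assumption: the B-butyl N-tosyl oxazaborolidinone from (S)-tryptophan is taken to deliver enol silanes to the Re face of aryl aldehydes, so the (R)-tryptophan-derived catalyst is specified for Si-face attack; should the sense be the reverse, the enantiomeric catalyst is used without other change.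

**Route**

Step 1
Reactants: 1 5-fluororesorcinol; 2 chloromethyl methyl ether
Product: 3 1-fluoro-3,5-bis(methoxymethoxy)benzene
Conditions: MOMCl, iPr2NEt, CH2Cl2, 0 °C to rt
Reagents that add atoms: chloromethyl methyl ether, COCCl
Why: O-alkylation of both phenols with an α-chloro ether (MOM protection) should proceed cleanly; the acetals later serve as directing groups and are removable without base.

Step 2
Reactants: 3 1-fluoro-3,5-bis(methoxymethoxy)benzene; 4 geranyl bromide
Product: 6 5-fluoro-2-[(2E)-3,7-dimethylocta-2,6-dien-1-yl]-1,3-bis(methoxymethoxy)benzene, via aryllithium 5 (not isolated)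
Conditions: n-BuLi, Et2O, 0 °C; then CuI (10 mol %), 4, THF, −40 °C to rt
Reagents that add atoms: geranyl bromide, BrC/C=C(\C)CCC=C(C)C
Why: Directed ortho-metalation under coordination control should remove the hydrogen flanked by the two OMOM groups (the stronger directors) in preference to that flanked by OMOM and F, and copper-catalysed SN2 allylation of the aryllithium should keep the (E)-alkene.

Step 3
Reactants: 6 5-fluoro-2-geranyl-1,3-bis(methoxymethoxy)benzene; 7 N-methoxy-N-methylacetamide
Product: 10 1-{6-fluoro-3-[(2E)-3,7-dimethylocta-2,6-dien-1-yl]-2,4-bis(methoxymethoxy)phenyl}ethan-1-one, via aryllithium 8 (not isolated), via tetrahedral lithium adduct 9 (not isolated)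
Conditions: s-BuLi, THF, −78 °C; then 7, −78 to −20 °C; H2O
Reagents that add atoms: N-methoxy-N-methylacetamide, CC(=O)N(C)OC
Why: A second directed ortho-metalation can only take place at the two symmetry-equivalent ring hydrogens flanked by F and OMOM; at −78 °C the ortho-fluoro aryllithium should not lose LiF, and acylation with the N-methoxy-N-methylamide stops at the ketone because the chelated tetrahedral adduct survives until quench.

Step 4
Reactants: 10 aryl methyl ketone; 11 chlorotrimethylsilane
Product: 13 ({1-[6-fluoro-3-geranyl-2,4-bis(methoxymethoxy)phenyl]ethenyl}oxy)trimethylsilane, via lithium enolate 12 (not isolated)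
Conditions: LiN(SiMe3)2, THF, −78 °C; then Me3SiCl, −78 to 0 °C; non-aqueous work-up (pentane, filtration), used directly
Reagents that add atoms: chlorotrimethylsilane, C[Si](C)(C)Cl
Why: The methyl group is the only enolisable position, so kinetic deprotonation and O-silylation should give a single enol silane.

Step 5
Reactants: 14 3,4-dihydroxy-5-methoxybenzaldehyde (5-hydroxyvanillin); 2 chloromethyl methyl ether
Product: 15 3-methoxy-4,5-bis(methoxymethoxy)benzaldehyde
Conditions: MOMCl, iPr2NEt, CH2Cl2, 0 °C to rt
Reagents that add atoms: chloromethyl methyl ether, COCCl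
Why: MOM protection of the catechol hydroxyls should leave the aldehyde and the methyl ether untouched and gives ring B with its final oxygenation pattern.

Step 6
Reactants: 13 enol silane of the ring A ketone (1.0 equiv); 15 ring B aldehyde (1.2 equiv)
Product: 18 (2S)-6-[(2E)-3,7-dimethylocta-2,6-dien-1-yl]-2-[3-methoxy-4,5-bis(methoxymethoxy)phenyl]-5,7-bis(methoxymethoxy)-2,3-dihydro-4H-chromen-4-one, via silyl aldol 16 (not isolated), via tetrabutylammonium alkoxide 17 (not isolated)
Conditions: (4R)-2-butyl-4-(1H-indol-3-ylmethyl)-3-tosyl-1,3,2-oxazaborolidin-5-one (C22H25BN2O4S, 20 mol %), EtCN, −78 °C; then Bu4N[Ph3SiF2] (30 mol %), THF, −78 to 0 °C; AcOH quench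
Reagents that add atoms: none
Why: Proposed new method: a one-pot formal [4+2] annulation in which the boron Lewis acid binds aldehyde 15, the terminal carbon of enol silane 13 (C3) adds through an open transition state and silyl transfer gives the (S)-β-silyloxy ketone 16 (Mukaiyama aldol), after which substoichiometric fluoride unmasks alkoxide 17, which adds to C8a and expels fluoride from the Meisenheimer adduct, the released fluoride desilylating the next molecule of 16 so that the chain is net neutral. The closest known reaction types are the oxazaborolidinone-catalysed aldol of aryl methyl ketone enol silanes with aryl aldehydes, the aldol–cyclisation of 1-methoxy-3-silyloxybutadienes with aldehydes to dihydropyranones (F here plays the part of the methoxy leaving group and the C4a=C8a bond of ring A that of the second diene double bond), and fluoride-relayed SNAr of silyl ethers on activated aryl fluorides. Ring C closes by a 6-endo-trig addition–elimination at C8a, the β-carbon of the vinylogous acyl fluoride C8a(F)=C4a–C4=O. The only new stereocentre, C2, is set by the catalyst, whose indole shields the Re face of the bound aldehyde so that C3 adds to the Si face, and it is carried through because the C2–O bond is not touched in the closure. The step needs ring closure to outrun retro-aldol cleavage and E1cB dehydration of 17 and needs the product to escape base-induced opening of ring C: ortho-acyl activation, the meta (non-deactivating) placing of O5 and O7 relative to C8a, fluoride as leaving group, the low standing concentration of alkoxide, the low temperature and the acetic acid quench are meant to secure this. Site selectivity is inherent, since C8a is the only ring A carbon with a leaving group and the only one the C2 alkoxide can reach in a six-membered transition state.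

Step 7
Reactants: 18 tetra-MOM flavanone
Product: 19 (2S)-2-(3,4-dihydroxy-5-methoxyphenyl)-6-[(2E)-3,7-dimethylocta-2,6-dien-1-yl]-5,7-dihydroxy-2,3-dihydro-4H-chromen-4-one (target)
Conditions: HCl (3 M in MeOH), MeOH, 45 °C; then pH 6 phosphate buffer
Reagents that add atoms: none
Why: Acid-catalysed acetal methanolysis should remove all four MOM groups; no base is present, so the retro-oxa-Michael pathway that racemises flavanones is closed and C2 should stay (S).

**Compound list**

1 | 5-fluororesorcinol (5-fluorobenzene-1,3-diol) | Oc1cc(O)cc(F)c1 | starting material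
2 | chloromethyl methyl ether (MOMCl) | COCCl | starting material
3 | 1-fluoro-3,5-bis(methoxymethoxy)benzene | COCOc1cc(F)cc(OCOC)c1 | intermediate
4 | geranyl bromide, (2E)-1-bromo-3,7-dimethylocta-2,6-diene | BrC/C=C(\C)CCC=C(C)C | starting material
5 | [4-fluoro-2,6-bis(methoxymethoxy)phenyl]lithium | [Li]c1c(OCOC)cc(F)cc1OCOC | intermediate (not isolated)
6 | 5-fluoro-2-[(2E)-3,7-dimethylocta-2,6-dien-1-yl]-1,3-bis(methoxymethoxy)benzene | COCOc1cc(F)cc(OCOC)c1C/C=C(\C)CCC=C(C)C | intermediate
7 | N-methoxy-N-methylacetamide | CC(=O)N(C)OC | starting material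
8 | {6-fluoro-3-[(2E)-3,7-dimethylocta-2,6-dien-1-yl]-2,4-bis(methoxymethoxy)phenyl}lithium | [Li]c1c(F)cc(OCOC)c(C/C=C(\C)CCC=C(C)C)c1OCOC | intermediate (not isolated)
9 | lithium 1-[6-fluoro-3-geranyl-2,4-bis(methoxymethoxy)phenyl]-1-[methoxy(methyl)amino]ethan-1-olate (tetrahedral adduct, racemic at the carbinol carbon) | CC(O[Li])(N(C)OC)c1c(F)cc(OCOC)c(C/C=C(\C)CCC=C(C)C)c1OCOC | intermediate (not isolated)
10 | 1-{6-fluoro-3-[(2E)-3,7-dimethylocta-2,6-dien-1-yl]-2,4-bis(methoxymethoxy)phenyl}ethan-1-one | CC(=O)c1c(F)cc(OCOC)c(C/C=C(\C)CCC=C(C)C)c1OCOC | intermediate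
11 | chlorotrimethylsilane | C[Si](C)(C)Cl | starting material
12 | lithium enolate of 10, lithium 1-[6-fluoro-3-geranyl-2,4-bis(methoxymethoxy)phenyl]ethen-1-olate | C=C(O[Li])c1c(F)cc(OCOC)c(C/C=C(\C)CCC=C(C)C)c1OCOC | intermediate (not isolated)
13 | ({1-[6-fluoro-3-geranyl-2,4-bis(methoxymethoxy)phenyl]ethenyl}oxy)trimethylsilane | C=C(O[Si](C)(C)C)c1c(F)cc(OCOC)c(C/C=C(\C)CCC=C(C)C)c1OCOC | intermediate
14 | 3,4-dihydroxy-5-methoxybenzaldehyde (5-hydroxyvanillin) | COc1cc(C=O)cc(O)c1O | starting material
15 | 3-methoxy-4,5-bis(methoxymethoxy)benzaldehyde | COc1cc(C=O)cc(OCOC)c1OCOC | intermediate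
16 | (3S)-1-[6-fluoro-3-geranyl-2,4-bis(methoxymethoxy)phenyl]-3-[3-methoxy-4,5-bis(methoxymethoxy)phenyl]-3-(trimethylsilyloxy)propan-1-one | COc1cc([C@@H](O[Si](C)(C)C)CC(=O)c2c(F)cc(OCOC)c(C/C=C(\C)CCC=C(C)C)c2OCOC)cc(OCOC)c1OCOC | intermediate (not isolated)
17 | tetrabutylammonium (1S)-3-[6-fluoro-3-geranyl-2,4-bis(methoxymethoxy)phenyl]-1-[3-methoxy-4,5-bis(methoxymethoxy)phenyl]-3-oxopropan-1-olate | COc1cc([C@@H]([O-])CC(=O)c2c(F)cc(OCOC)c(C/C=C(\C)CCC=C(C)C)c2OCOC)cc(OCOC)c1OCOC.CCCC[N+](CCCC)(CCCC)CCCC | intermediate (not isolated)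
18 | (2S)-6-[(2E)-3,7-dimethylocta-2,6-dien-1-yl]-2-[3-methoxy-4,5-bis(methoxymethoxy)phenyl]-5,7-bis(methoxymethoxy)-2,3-dihydro-4H-chromen-4-one | COc1cc([C@@H]2CC(=O)c3c(cc(OCOC)c(C/C=C(\C)CCC=C(C)C)c3OCOC)O2)cc(OCOC)c1OCOC | intermediate
19 | (2S)-2-(3,4-dihydroxy-5-methoxyphenyl)-6-[(2E)-3,7-dimethylocta-2,6-dien-1-yl]-5,7-dihydroxy-2,3-dihydro-4H-chromen-4-one | COc1cc([C@@H]2CC(=O)c3c(cc(O)c(C/C=C(\C)CCC=C(C)C)c3O)O2)cc(O)c1O | target

**Totals and risks**

Total step count: 7
Longest linear sequence: 6 steps (steps 1, 2, 3, 4, 6, 7)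

Steps most likely to fail:

1. Step 6 (proposed new method). Once the alkoxide is unmasked it may fragment by retro-aldol cleavage and recombine outside catalyst control, which erodes enantiopurity, or dehydrate by E1cB, faster than it closes onto the electron-rich, twisted aryl ketone. Prolonged contact with fluoride could also open ring C by β-elimination. The fallback uses known chemistry and removes the carbonyl during ring closure. It sets out from 13 (with 15): the aldol stage alone, followed by aqueous HCl work-up, should give (3S)-1-[6-fluoro-3-geranyl-2,4-bis(methoxymethoxy)phenyl]-3-hydroxy-3-[3-methoxy-4,5-bis(methoxymethoxy)phenyl]propan-1-one F1. Narasaka–Prasad reduction (Et2BOMe, NaBH4, THF/MeOH, −78 °C) should give the syn-diol (1R,3S)-1-[6-fluoro-3-geranyl-2,4-bis(methoxymethoxy)phenyl]-3-[3-methoxy-4,5-bis(methoxymethoxy)phenyl]propane-1,3-diol F2. Intramolecular SNAr of its dialkoxide (KN(SiMe3)2, 18-crown-6, THF, 60 °C) cannot be undone by retro-aldol, and only the C3 alkoxide can reach the C–F carbon; it should give (2S,4R)-6-geranyl-2-[3-methoxy-4,5-bis(methoxymethoxy)phenyl]-5,7-bis(methoxymethoxy)-3,4-dihydro-2H-chromen-4-ol F3. Oxidation with Dess–Martin periodinane (NaHCO3, CH2Cl2) brings the material back to the route at 18.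

2. Step 2. Metalation may occur in part at the carbon between F and OMOM (acidity control instead of coordination control), which would lead to the regioisomeric geranyl arene or, by loss of LiF, to aryne-derived products. The fallback fixes the site with a halogen. It sets out from 1: iodination (I2, NaHCO3, H2O, 0 °C) between the two hydroxyls and para to fluorine should give 5-fluoro-2-iodobenzene-1,3-diol F4. MOM protection (MOMCl, iPr2NEt, CH2Cl2) should give 5-fluoro-2-iodo-1,3-bis(methoxymethoxy)benzene F5. Iodine–lithium exchange (n-BuLi, THF, −78 °C) generates aryllithium 5 without ambiguity, and the route is rejoined at 5 (CuI, geranyl bromide, to 6).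

3. Step 7. Under protic acid the geranyl alkenes may cyclise onto the flanking C5 and C7 phenols, or add HCl or methanol, before all four acetals are cleaved. The fallback replaces protic solvolysis by aprotic silyl transfer. It sets out from 18: Me3SiOTf and 2,2'-bipyridyl (CH2Cl2, 0 °C) should exchange each aryl MOM ether for a silyl ether by way of a methoxymethyl-pyridinium species, giving (2S)-6-geranyl-2-[3-methoxy-4,5-bis(trimethylsilyloxy)phenyl]-5,7-bis(trimethylsilyloxy)-2,3-dihydro-4H-chromen-4-one F6. Hydrolysis of the aryl silyl ethers in aqueous MeOH at rt returns to the route at 19.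

**Further compounds**

F1 | step 6 | (3S)-1-[6-fluoro-3-geranyl-2,4-bis(methoxymethoxy)phenyl]-3-hydroxy-3-[3-methoxy-4,5-bis(methoxymethoxy)phenyl]propan-1-one | COc1cc([C@@H](O)CC(=O)c2c(F)cc(OCOC)c(C/C=C(\C)CCC=C(C)C)c2OCOC)cc(OCOC)c1OCOC
F2 | step 6 | (1R,3S)-1-[6-fluoro-3-geranyl-2,4-bis(methoxymethoxy)phenyl]-3-[3-methoxy-4,5-bis(methoxymethoxy)phenyl]propane-1,3-diol | COc1cc([C@@H](O)C[C@@H](O)c2c(F)cc(OCOC)c(C/C=C(\C)CCC=C(C)C)c2OCOC)cc(OCOC)c1OCOC
F3 | step 6 | (2S,4R)-6-geranyl-2-[3-methoxy-4,5-bis(methoxymethoxy)phenyl]-5,7-bis(methoxymethoxy)-3,4-dihydro-2H-chromen-4-ol | COc1cc([C@@H]2C[C@@H](O)c3c(cc(OCOC)c(C/C=C(\C)CCC=C(C)C)c3OCOC)O2)cc(OCOC)c1OCOC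
F4 | step 2 | 5-fluoro-2-iodobenzene-1,3-diol | Oc1cc(F)cc(O)c1I
F5 | step 2 | 5-fluoro-2-iodo-1,3-bis(methoxymethoxy)benzene | COCOc1cc(F)cc(OCOC)c1I
F6 | step 7 | (2S)-6-geranyl-2-[3-methoxy-4,5-bis(trimethylsilyloxy)phenyl]-5,7-bis(trimethylsilyloxy)-2,3-dihydro-4H-chromen-4-one | COc1cc([C@@H]2CC(=O)c3c(cc(O[Si](C)(C)C)c(C/C=C(\C)CCC=C(C)C)c3O[Si](C)(C)C)O2)cc(O[Si](C)(C)C)c1O[Si](C)(C)C
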